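**The decision.** I meant to leave the charge of the four new flasks as it stood and to change the bath, so I needed one figure for how fast a flask quickens with temperature.

all flasks: free catalyst 24 mM

| flask | starting material | second substrate | temperature | remark | time |
|---|---|---|---|---|---|
| red | 0.40 M | 0.80 M | 51 °C | run made earlier |  |
| ochre | 1.6 M | 0.80 M | 76 °C | run made earlier |  |
| grey | 0.80 M | 1.2 M | 51 °C | run made earlier |  |
| birch | 0.80 M | 0.800 M | 85 °C |  | 25 min |
| alder | 0.80 M | 0.800 M | 55 °C |  | 25 min |
| larch | 0.80 M | 0.800 M | 70 °C |  | 25 min |
| maple | 0.80 M | 0.800 M | 40 °C |  | 25 min |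

| run | time / min | target / % | starting material / % |
|---|---|---|---|
| red | 8.00 | 2 | 97 |
| red | 15.0 | 5 | 95 |
| red | 30.0 | 8 | 94 |
| red | 50.0 | 12 | 86 |
| red | 120 | 29 | 71 |
| ochre | 2.50 | 6 | 91 |
| ochre | 5.00 | 12 | 89 |
| ochre | 10.0 | 25 | 76 |
| ochre | 15.0 | 35 | 64 |
| ochre | 30.0 | 56 | 44 |
| grey | 8.00 | 5 | 99 |
| grey | 15.0 | 4 | 98 |
| grey | 30.0 | 7 | 95 |
| grey | 50.0 | 10 | 93 |
| grey | 120 | 23 | 77 |

(scatter of a reading: 1.5 percentage points)

- the flask that comes out highest in amount of target, in percent of the starting material charged, or "all alike" when all lie within 1.5 percentage points (birch / alder / larch / maple / all alike)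
- target at the end, in percent of the starting material charged, birch
- target at the end, in percent of the starting material charged, alder
- target at the end, in percent of the starting material charged, larch
- target at the end, in percent of the starting material charged, maple



**Time constants.** In each run target and starting material summed to about the charge, so I read each as a first-order decay, whose time constant is the elapsed time over the logarithm of the inverse fraction left. The last readings gave 350 min for red, 459 min for grey and 36.5 min for ochre at 76 °C. Red and ochre carried the [second substrate] of the new charge and grey carried more, so I set grey aside; ochre's time constant read 34.8 min at 15.0 min against 36.5 min at the end, while its [starting material] fell to 44% of the charge, so I let that amount go and took red's 350 min for 51 °C.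

**Doubling span.** Between those two temperatures the time constant fell by a factor of 9.59, which came to 7.67 K: this doubling span, the degrees of bath that halve the time constant, was my carried figure. Stepped up from ochre, it gave 16.2 min for birch, shorter than the run of 25 min, hence 78.6% of target. Stepped down, it gave 947 min for maple, far longer than the run, hence 2.61%. So I chose birch.

**The forecast.** The forecast also named birch, with 80% there (60% to 92%), then 9% for alder, 35% for larch and 2% for maple, and it said that the hottest value “is an extrapolation, so it is the least certain”.

**The result.** Birch came out highest, at 76.8%, with alder at 10.4%, larch at 35.5% and maple at 2.88%. One span had covered flasks in which free catalyst ended at 75.3% of its charge in birch and 23.3% in maple. Read back from the result, birch's time constant was 17.1 min, against the 16.2 min the span had stepped to.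

    starting material + free catalyst ⇌ catalyst intermediate A (K = 1.70 /M, k = 0.0230 /M/s, Ea = 70.0 kJ/mol, ΔH = −57.0 kJ/mol)
    catalyst intermediate A → free catalyst + target (k = 0.230 /s, Ea = 75.0 kJ/mol)
    second substrate + free catalyst ⇌ catalyst intermediate B (K = 3.30 /M, k = 0.0160 /M/s, Ea = 50.0 kJ/mol, ΔH = −45.0 kJ/mol)
    catalyst intermediate B → free catalyst + second product (k = 0.0110 /s, Ea = 93.0 kJ/mol)
    starting material + free catalyst → spent catalyst (k = 4.10 × 10⁻⁵ /M/s, Ea = 77.0 kJ/mol)
    (constants at 70 °C)

**Second flask.** Birch run at 70 °C has larch's charge and temperature, and the span steps ochre's time constant up to 62.9 min, which gives 32.8% of target. The computed flask gives 35.5%.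

The earlier runs and the new flask are calculated on assumed constants; the scatter is artificial.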